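## Analysis of the target

Target 14 is an open-chain molecule whose only rings are two arenes: ring A (3,4-dimethoxyphenyl) sits on the carbinol carbon C1, and ring B (4-methoxyphenyl) ends an (E)-styrenyl arm (C4 methylene, C5=C6 alkene) that branches from the methine C2. C1 (S, secondary benzylic alcohol) and C2 (R) are the only stereocentres; they are adjacent, and in the zigzag C3–C2–C1–ring A the C1 hydroxyl and the C4 arm lie on the same side (syn). C3 is a primary carbon whose oxygen (O3) carries a (Z)-2-(hydroxymethyl)but-2-enoyl group, with the methyl cis to the ester carbonyl, the less stable, angelate-like geometry.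

The sensitive points are these: the para-alkoxy benzylic alcohol ionises under acid, the Z-enoate can isomerise by reversible conjugate addition, its allylic hydroxymethyl group is open to SN2' attack, the acyl group can migrate from O3 to O1, and the styrene must survive every reduction. The difficulty is to fix two contiguous stereocentres in a flexible chain with no ring to lean on, to tell the two core hydroxyls apart, and to build a trisubstituted alkene against its thermodynamic bias.

The strategy rests on the array O1–C1–C2–C3–O3, which is the reduced form of a 2-substituted 3-aryl-3-oxopropanoate. At that oxidation level C2 lies between two carbonyls and loses its configuration freely, so it can be set together with C1 by reducing only the C1 ketone.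

## Retrosynthetic reasoning

**14 from 13 (O–Si bond).** The last operation is removal of a silyl group from the allylic hydroxymethyl oxygen of 13. The mask is needed because the acid partner would otherwise carry a free primary hydroxyl that competes in the acylation. The forward step must cleave O–Si without moving the acyl group to O1 and without ionising C1.

**13 from diol 6 and acid 11 (acyl C–O3 bond).** This is the one bond that separates the two independent stereochemical problems: the C1/C2 pair in 6 and the alkene geometry in 11. Cutting it makes the route convergent. The forward reaction, through mixed anhydride 12, has to acylate the primary hydroxyl of 6 in the presence of the hindered benzylic one and must not erode the Z geometry.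

**11 from 10, 9 and alkyne 7 (C2'–CH2OH and C3'–H bonds).** Acid 11 is traced through its ethyl ester 10 and the free alcohol 9 to ynoate 7. The hydrogen at C3' and the hydroxymethyl carbon at C2' are cis in the target, so both are added to the same face of the triple bond of 7 through allenolate 8. The geometry then comes from the mechanism of the addition and not from an equilibrium, which would favour the wrong isomer.

**6 from 5 (oxidation level of C3).** Raising C3 of diol 6 to the ester level gives β-hydroxy ester 5. The forward step is an ester reduction that touches neither stereocentre and leaves the styrene alone.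

**5 from 4 (C1–H bond, both stereocentres).** Removing the hydride from C1 gives β-keto ester 4, in which C2 is stereolabile. Only one bond is cut, yet both stereocentres go back to a racemate. The forward reduction must select one ketone face and one C2 configuration while the C2 enantiomers interconvert, and must ignore the ester and the alkene.

**4 from 3 and 2 (C2–C4 bond), 2 from 1.** C2 of 4 is the carbon between the two carbonyls of commercial keto ester 3, so it is the natural nucleophile. The C4–C6 arm is an allyl electrophile, carbonate 2, made from commercial alcohol 1, which already holds the E alkene and ring B. The forward reaction must alkylate once, at carbon, at the unsubstituted allyl terminus.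

## Alternatives that were turned down

Alternative 1: hydroboration and B-alkyl Suzuki coupling (C4–C5 bond).
- Disconnection and key step: the 1,1-disubstituted alkene of the bis-TBS ether of (R)-1-(3,4-dimethoxyphenyl)-2-methylenepropane-1,3-diol A1 would be hydroborated with 9-BBN, hydrogen going to C2 and boron to C4 under the influence of C1. The alkylborane would be coupled in the same flask with (E)-1-(2-bromovinyl)-4-methoxybenzene A2 under Pd(dppf)Cl2. The product would be the bis-TBS ether of (1S,2R,E)-1-(3,4-dimethoxyphenyl)-2-(hydroxymethyl)-5-(4-methoxyphenyl)pent-4-en-1-ol A3, the doubly silylated form of diol 6.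
- For it: the sp3–sp2 coupling is dependable, the E geometry is bought with A2, and the usual sense of 1,2-induction with bulky dialkylboranes places the new arm syn to O1, as required. On late-stage convergence it is stronger than the chosen route.
- Against it: C1 of A1 must be made enantiopure beforehand, by an asymmetric or resolving step on a Morita–Baylis–Hillman-type alcohol that forms sluggishly from an electron-rich aryl aldehyde. The diastereoselectivity at C2 is substrate control of uncertain size for an aryl carbinol silyl ether flanked by a silyloxymethyl group. The two TBS ethers of A3 must later be told apart before the acylation.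
- Comparison: several more steps lead up to A1 and a selective desilylation follows A3, whereas the chosen route takes both absolute and relative configuration from one catalyst acting on a racemate two steps from commercial material.

Alternative 2: dianionic Ireland–Claisen rearrangement (C2–C4 bond).
- Disconnection and key step: the alkoxide–enolate dianion of (R)-1-(4-methoxyphenyl)allyl 3-hydroxypropanoate A4 would rearrange through a chair to (R,E)-2-(hydroxymethyl)-5-(4-methoxyphenyl)pent-4-enoic acid A5, creating the C2–C4 bond and the E alkene together.
- For it: chirality transfer in a [3,3] shift is stereospecific, and the E-styrene of A5 comes for free. On these points it is at least as strong as the chosen route, because C2 arises from a specific event and not from a choice between diastereomeric transition states.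
- Against it: only C2 is set in A5. C1 still needs conversion of the carboxyl group of A5 into the aryl ketone and a diastereoselective reduction, which is the problem the chosen route solves at the start. A4 is a para-methoxybenzylic, allylic ester that ionises, racemises and transposes easily, and it must itself be made enantiopure. The enolate geometry of the dianion, which decides the sense at C2, is not secure.
- Comparison: the chosen route needs fewer steps, uses commercial precursors and sets both centres in one operation.

Alternative 3: asymmetric hydroxymethylation, then Evans–Tishchenko reduction (C2–C3 bond).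
- Disconnection and key step: {[(1Z,4E)-1-(3,4-dimethoxyphenyl)-5-(4-methoxyphenyl)penta-1,4-dien-1-yl]oxy}trimethylsilane A6, a (Z)-silyl enol ether, would undergo catalytic asymmetric hydroxymethylation in aqueous medium (Sc(OTf)3 with a chiral 2,2'-bipyridine diol). The product would be (R,E)-1-(3,4-dimethoxyphenyl)-2-(hydroxymethyl)-5-(4-methoxyphenyl)pent-4-en-1-one A7, with the C2–C3 bond and the C2 stereocentre newly formed.
- For it: a later Evans–Tishchenko step on A7 could reduce C1 and place an acyl group on O3 in one operation. On differentiation of the two hydroxyls this is stronger than the chosen route.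
- Against it: A7 holds its only stereocentre next to an aryl ketone and β to a hydroxyl, so enolisation and dehydration to the α-methylene ketone threaten it at every step. A6 must be made geometrically pure from a ketone that itself needs several steps. The Evans–Tishchenko reaction normally relays from a secondary carbinol to give a 1,3-anti diol; here the carbinol carbon is C3, a methylene, so induction would have to come from C2, and the sense needed for the syn relation is not assured. The acyl group delivered would come from a simple aldehyde and would have to be exchanged, because a Z-enal is a poor and labile hydride donor.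
- Comparison: the chosen route turns the lability of C2 into the basis of the method and passes through a configurationally robust β-hydroxy ester.

Key step: step 3

Assumption: on aryl ketone 4 the (S,S)-configured catalyst is taken to show the facial sense it shows on simple aryl alkyl ketones (aryl group beside the η6-arene, giving the (S)-carbinol); if the opposite sense were found, the mirror-image catalyst would be used with no other change.

## Route

Step 1
Reactants: 1 (E)-3-(4-methoxyphenyl)prop-2-en-1-ol
Product: 2 methyl (E)-3-(4-methoxyphenyl)prop-2-en-1-yl carbonate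
Conditions: ClCO2Me, pyridine, CH2Cl2, 0 °C → rt
Reagents that add atoms: methyl chloroformate, COC(=O)Cl
Why: O-acylation of a primary allylic alcohol by a chloroformate under amine buffering; the medium stays basic, so the electron-rich cinnamyl system does not ionise, and the carbonate is a stable allyl donor in place of a labile allylic halide.

Step 2
Reactants: 3 ethyl 3-(3,4-dimethoxyphenyl)-3-oxopropanoate; 2 methyl (E)-3-(4-methoxyphenyl)prop-2-en-1-yl carbonate
Product: 4 ethyl (E)-2-(3,4-dimethoxybenzoyl)-5-(4-methoxyphenyl)pent-4-enoate (racemic)
Conditions: Pd(PPh3)4 (2 mol%), THF, rt (3 in slight excess)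
Reagents that add atoms: none
Why: Tsuji–Trost allylic alkylation: zerovalent palladium ionises the carbonate to an aryl-substituted π-allyl complex with loss of CO2, the methoxide set free deprotonates 3, and the soft enolate attacks the unsubstituted allyl terminus to give the linear (E) product. A small excess of 3 limits double allylation, and C2 is deliberately formed racemic.

Step 3
Reactants: 4 ethyl (E)-2-(3,4-dimethoxybenzoyl)-5-(4-methoxyphenyl)pent-4-enoate (racemic)
Product: 5 ethyl (2S,E)-2-[(S)-(3,4-dimethoxyphenyl)(hydroxy)methyl]-5-(4-methoxyphenyl)pent-4-enoate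
Conditions: RuCl(p-cymene)[(S,S)-TsDPEN] (1–2 mol%), HCO2H/Et3N (5:2), CH2Cl2, 30 °C
Reagents that add atoms: none
Why: Noyori–Ikariya asymmetric transfer hydrogenation with dynamic kinetic resolution of a 2-substituted β-keto ester: formate turns the chloride precatalyst into the 18-electron divalent ruthenium hydride, which passes Ru–H and N–H to the ketone C=O through a six-membered outer-sphere transition state, and loss of CO2 makes the reduction irreversible. No ring is closed and no skeletal bond is formed; the only new bond is C1–H. C1 is controlled by the catalyst: the aryl ketone docks with ring A beside the η6-p-cymene (C–H/π contact), which with the (S,S)-ligand exposes the face leading to the (S)-carbinol. C2 is controlled by the preference of that transition state for one enantiomer of 4: hydride should arrive anti to the cinnamyl arm while the ester carbonyl lies near the ketone oxygen and the ligand N–H, which gives the syn (2S) relation, and the slower enantiomer is fed back through the enol. The resolution is dynamic because the C2–H lies between two carbonyls and exchanges in the amine–formate medium much faster than the electron-rich, slowly reduced dimethoxybenzoyl ketone is consumed. Chemoselectivity follows from the mechanism: the coordinatively saturated hydride offers no site to the styrene and does not reduce the ester. Once C1 is sp3, C2 is flanked by one carbonyl only and should no longer epimerise under the conditions.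

Step 4
Reactants: 5 ethyl (2S,E)-2-[(S)-(3,4-dimethoxyphenyl)(hydroxy)methyl]-5-(4-methoxyphenyl)pent-4-enoate
Product: 6 (1S,2R,E)-1-(3,4-dimethoxyphenyl)-2-(hydroxymethyl)-5-(4-methoxyphenyl)pent-4-en-1-ol
Conditions: LiBH4, THF, 0 °C → rt; aq. NH4Cl
Reagents that add atoms: none
Why: Ester reduction by LiBH4, helped by lithium chelation to the β-alkoxide; the styrene and aryl ethers are inert and neither stereocentre is at the reacting carbon (the C2 descriptor changes from S to R only because the priorities change).

Step 5
Reactants: 7 ethyl but-2-ynoate
Product: 9 ethyl (Z)-2-(hydroxymethyl)but-2-enoate, via aluminium allenolate 8 (not isolated)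
Conditions: i-Bu2AlH, HMPA, THF, 0 °C, then 7; then monomeric CH2O in THF, −78 → −40 °C; aq. KNaC4H4O6
Reagents that add atoms: formaldehyde, C=O; diisobutylaluminium hydride, CC(C)C[AlH]CC(C)C (its aluminium stays only in 8)
Why: Reductive aldol (vinylalumination) of an ynoate: the amide-complexed aluminium hydride adds in conjugate fashion to give allenolate 8, whose central carbon attacks the aldehyde in the plane of the C3' substituents from the side of C3'–H and not C3'–CH3. The hydroxymethyl group therefore ends cis to H and the methyl cis to the ester, the (Z)-enoate, and low temperature preserves this kinetic geometry.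

Step 6
Reactants: 9 ethyl (Z)-2-(hydroxymethyl)but-2-enoate
Product: 10 ethyl (Z)-2-{[(tert-butyldimethylsilyl)oxy]methyl}but-2-enoate
Conditions: TBSCl, imidazole, CH2Cl2, 0 °C → rt
Reagents that add atoms: tert-butyldimethylsilyl chloride, CC(C)(C)[Si](C)(C)Cl
Why: Silylation of a primary allylic alcohol under imidazole catalysis; the conditions are too mild to add to or isomerise the enoate.

Step 7
Reactants: 10 ethyl (Z)-2-{[(tert-butyldimethylsilyl)oxy]methyl}but-2-enoate
Product: 11 (Z)-2-{[(tert-butyldimethylsilyl)oxy]methyl}but-2-enoic acid
Conditions: LiOH·H2O, THF/H2O, rt; then cold dilute HCl to pH 4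
Reagents that add atoms: lithium hydroxide, [Li+].[OH-]
Why: Saponification: hydroxide attacks the ester carbonyl and not the α,β-disubstituted β-carbon, so no reversible conjugate addition scrambles the geometry. The primary TBS ether tolerates aqueous LiOH and a brief, cold, weakly acidic work-up.

Step 8
Reactants: 11 (Z)-2-{[(tert-butyldimethylsilyl)oxy]methyl}but-2-enoic acid; 6 (1S,2R,E)-1-(3,4-dimethoxyphenyl)-2-(hydroxymethyl)-5-(4-methoxyphenyl)pent-4-en-1-ol
Product: 13 (2R,E)-2-[(S)-(3,4-dimethoxyphenyl)(hydroxy)methyl]-5-(4-methoxyphenyl)pent-4-en-1-yl (Z)-2-{[(tert-butyldimethylsilyl)oxy]methyl}but-2-enoate, via mixed anhydride 12 (not isolated)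
Conditions: 2,4,6-Cl3C6H2COCl, Et3N, toluene, rt; then 6, DMAP (cat.), 0 °C → rt
Reagents that add atoms: 2,4,6-trichlorobenzoyl chloride, O=C(Cl)c1c(Cl)cc(Cl)cc1Cl (its atoms stay only in 12)
Why: Yamaguchi esterification: the alcohol attacks the enoyl carbonyl of 12 because the aroyl carbonyl is shielded by two ortho chlorines, and the primary hydroxyl of 6 reacts well ahead of the branched benzylic one. Substoichiometric DMAP at low temperature keeps nucleophile-induced Z→E isomerisation and double acylation down.

Step 9
Reactants: 13 (2R,E)-2-[(S)-(3,4-dimethoxyphenyl)(hydroxy)methyl]-5-(4-methoxyphenyl)pent-4-en-1-yl (Z)-2-{[(tert-butyldimethylsilyl)oxy]methyl}but-2-enoate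
Product: 14 (2R,E)-2-[(S)-(3,4-dimethoxyphenyl)(hydroxy)methyl]-5-(4-methoxyphenyl)pent-4-en-1-yl (Z)-2-(hydroxymethyl)but-2-enoate
Conditions: HF·pyridine, pyridine, THF, 0 °C → rt
Reagents that add atoms: none
Why: Fluoride cleavage of a primary silyl ether; the pyridine-buffered reagent is not basic enough to drive 1,3-acyl migration or conjugate addition and not acidic enough to ionise the dimethoxybenzylic alcohol.

## Compound list

1 | (E)-3-(4-methoxyphenyl)prop-2-en-1-ol | OC/C=C/c1ccc(OC)cc1 | starting material
2 | methyl (E)-3-(4-methoxyphenyl)prop-2-en-1-yl carbonate | COC(=O)OC/C=C/c1ccc(OC)cc1 | intermediate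
3 | ethyl 3-(3,4-dimethoxyphenyl)-3-oxopropanoate | CCOC(=O)CC(=O)c1ccc(OC)c(OC)c1 | starting material
4 | ethyl (E)-2-(3,4-dimethoxybenzoyl)-5-(4-methoxyphenyl)pent-4-enoate, racemic | CCOC(=O)C(C/C=C/c1ccc(OC)cc1)C(=O)c1ccc(OC)c(OC)c1 | intermediate
5 | ethyl (2S,E)-2-[(S)-(3,4-dimethoxyphenyl)(hydroxy)methyl]-5-(4-methoxyphenyl)pent-4-enoate | CCOC(=O)[C@@H](C/C=C/c1ccc(OC)cc1)[C@H](O)c1ccc(OC)c(OC)c1 | intermediate
6 | (1S,2R,E)-1-(3,4-dimethoxyphenyl)-2-(hydroxymethyl)-5-(4-methoxyphenyl)pent-4-en-1-ol | OC[C@@H](C/C=C/c1ccc(OC)cc1)[C@H](O)c1ccc(OC)c(OC)c1 | intermediate
7 | ethyl but-2-ynoate | CC#CC(=O)OCC | starting material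
8 | diisobutylaluminium 1-ethoxybuta-1,2-dien-1-olate (aluminium allenolate) | CC=C=C(OCC)O[Al](CC(C)C)CC(C)C | intermediate
9 | ethyl (Z)-2-(hydroxymethyl)but-2-enoate | C/C=C(/CO)C(=O)OCC | intermediate
10 | ethyl (Z)-2-{[(tert-butyldimethylsilyl)oxy]methyl}but-2-enoate | C/C=C(/CO[Si](C)(C)C(C)(C)C)C(=O)OCC | intermediate
11 | (Z)-2-{[(tert-butyldimethylsilyl)oxy]methyl}but-2-enoic acid | C/C=C(/CO[Si](C)(C)C(C)(C)C)C(=O)O | intermediate
12 | (Z)-2-{[(tert-butyldimethylsilyl)oxy]methyl}but-2-enoic 2,4,6-trichlorobenzoic anhydride | C/C=C(/CO[Si](C)(C)C(C)(C)C)C(=O)OC(=O)c1c(Cl)cc(Cl)cc1Cl | intermediate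
13 | (2R,E)-2-[(S)-(3,4-dimethoxyphenyl)(hydroxy)methyl]-5-(4-methoxyphenyl)pent-4-en-1-yl (Z)-2-{[(tert-butyldimethylsilyl)oxy]methyl}but-2-enoate | C/C=C(/CO[Si](C)(C)C(C)(C)C)C(=O)OC[C@@H](C/C=C/c1ccc(OC)cc1)[C@H](O)c1ccc(OC)c(OC)c1 | intermediate
14 | (2R,E)-2-[(S)-(3,4-dimethoxyphenyl)(hydroxy)methyl]-5-(4-methoxyphenyl)pent-4-en-1-yl (Z)-2-(hydroxymethyl)but-2-enoate | C/C=C(/CO)C(=O)OC[C@@H](C/C=C/c1ccc(OC)cc1)[C@H](O)c1ccc(OC)c(OC)c1 | target

## Step count and least certain steps

Total: 9 steps. Longest linear sequence: 6 steps (steps 1, 2, 3, 4, 8, 9, from 1 to 14). The acid branch (steps 5–7) joins at step 8.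

**Step 3 (key step).** The likely failure is poor discrimination between the two interconverting C2 enantiomers of 4, that is, a low syn preference. An open-chain 2-alkyl-3-aryl-3-oxo ester can also react through a Felkin-type arrangement with the ester anti to the hydride, which leads to the anti relation. Sluggish reduction of the electron-rich ketone is a second, lesser risk. The sense at C1 is the more secure element.
Fallback: move the same reduction to the β-keto amide class, for which the syn outcome with this catalyst family is the better established. It sets out from 3. Aminolysis with morpholine (toluene, reflux, cat. DMAP) should give 1-(3,4-dimethoxyphenyl)-3-(morpholin-4-yl)propane-1,3-dione F1. Allylation with 2 under Pd(PPh3)4 as in step 2 should give racemic (E)-1-(3,4-dimethoxyphenyl)-2-[3-(4-methoxyphenyl)prop-2-en-1-yl]-3-(morpholin-4-yl)propane-1,3-dione F2. The RuCl(p-cymene)[(S,S)-TsDPEN]/HCO2H–Et3N reduction should then give (2S,E)-2-[(S)-(3,4-dimethoxyphenyl)(hydroxy)methyl]-5-(4-methoxyphenyl)-1-(morpholin-4-yl)pent-4-en-1-one F3. Reduction of the tertiary amide to the primary alcohol with LiNH2BH3 (THF, 0 °C → rt) comes back to the route at 6.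

**Step 5.** The Z geometry may erode if the aluminium allenolate or the aluminium aldolate equilibrates on warming. The ester may suffer 1,2-reduction, and capture of the monomeric aldehyde may be inefficient.
Fallback: fix the geometry by two stereoretentive metal exchanges. It sets out from 7. Syn hydrostannation (Bu3SnH, Pd(PPh3)4, THF) should give ethyl (E)-2-(tributylstannyl)but-2-enoate F4. Iododestannylation (I2, CH2Cl2, 0 °C) should give ethyl (E)-2-iodobut-2-enoate F5 with retention. Stille coupling with Bu3SnCH2OH (Pd(PPh3)4, dioxane, 80 °C) comes back to the route at 9.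

**Step 8.** The Z geometry may be lost through reversible conjugate addition of DMAP or chloride to the activated acyl species, and some acylation may occur at the benzylic hydroxyl.
Fallback: reverse the polarity of the ester formation. It sets out from 6 and 11. A Mitsunobu coupling (PPh3, DIAD, THF, 0 °C) activates the primary hydroxyl of 6 as its oxyphosphonium ion and lets the carboxylate of 11 displace it, so the acyl carbon never becomes electrophilic; it comes back to the route at 13.

**Step 9.** The enoyl group may migrate from O3 to O1, or the ester may be cleaved, if the fluoride medium turns basic.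
Fallback: an endgame without any silyl group. It sets out from 6 and 9. Selective sulfonylation of the primary hydroxyl of 6 (TsCl, pyridine, 0 °C) should give (2R,E)-2-[(S)-(3,4-dimethoxyphenyl)(hydroxy)methyl]-5-(4-methoxyphenyl)pent-4-en-1-yl 4-methylbenzenesulfonate F6. Saponification of 9 (LiOH, THF/H2O) should give (Z)-2-(hydroxymethyl)but-2-enoic acid F7. Displacement of the sulfonate by the caesium carboxylate of F7 (Cs2CO3, 0.5 equiv, DMF, 40 °C) comes back to the route at 14.

**Step 2.** Double allylation may compete, and the donor aryl group may draw some attack to the benzylic terminus of the π-allyl complex.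
Fallback: a classical enolate alkylation. It sets out from 1. PBr3 (Et2O, 0 °C) should give (E)-1-(3-bromoprop-1-en-1-yl)-4-methoxybenzene F8, used at once. C-alkylation of 3 with K2CO3 in acetone comes back to the route at 4.

## Further compounds

F1 | step 3 | 1-(3,4-dimethoxyphenyl)-3-(morpholin-4-yl)propane-1,3-dione | COc1ccc(cc1OC)C(=O)CC(=O)N1CCOCC1
F2 | step 3 | (E)-1-(3,4-dimethoxyphenyl)-2-[3-(4-methoxyphenyl)prop-2-en-1-yl]-3-(morpholin-4-yl)propane-1,3-dione, racemic | COc1ccc(/C=C/CC(C(=O)N2CCOCC2)C(=O)c2ccc(OC)c(OC)c2)cc1
F3 | step 3 | (2S,E)-2-[(S)-(3,4-dimethoxyphenyl)(hydroxy)methyl]-5-(4-methoxyphenyl)-1-(morpholin-4-yl)pent-4-en-1-one | O=C(N1CCOCC1)[C@@H](C/C=C/c1ccc(OC)cc1)[C@H](O)c1ccc(OC)c(OC)c1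
F4 | step 5 | ethyl (E)-2-(tributylstannyl)but-2-enoate | C/C=C(/[Sn](CCCC)(CCCC)CCCC)C(=O)OCC
F5 | step 5 | ethyl (E)-2-iodobut-2-enoate | C/C=C(/I)C(=O)OCC
F0 | step 8 | none | none
F6 | step 9 | (2R,E)-2-[(S)-(3,4-dimethoxyphenyl)(hydroxy)methyl]-5-(4-methoxyphenyl)pent-4-en-1-yl 4-methylbenzenesulfonate | Cc1ccc(cc1)S(=O)(=O)OC[C@@H](C/C=C/c1ccc(OC)cc1)[C@H](O)c1ccc(OC)c(OC)c1
F7 | step 9 | (Z)-2-(hydroxymethyl)but-2-enoic acid | C/C=C(/CO)C(=O)O
F8 | step 2 | (E)-1-(3-bromoprop-1-en-1-yl)-4-methoxybenzene | BrC/C=C/c1ccc(OC)cc1
A1 | alternative 1 | bis(tert-butyldimethylsilyl) ether of (R)-1-(3,4-dimethoxyphenyl)-2-methylenepropane-1,3-diol | C=C(CO[Si](C)(C)C(C)(C)C)[C@H](O[Si](C)(C)C(C)(C)C)c1ccc(OC)c(OC)c1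
A2 | alternative 1 | (E)-1-(2-bromovinyl)-4-methoxybenzene | COc1ccc(/C=C/Br)cc1
A3 | alternative 1 | bis(tert-butyldimethylsilyl) ether of (1S,2R,E)-1-(3,4-dimethoxyphenyl)-2-(hydroxymethyl)-5-(4-methoxyphenyl)pent-4-en-1-ol | CC(C)(C)[Si](C)(C)OC[C@@H](C/C=C/c1ccc(OC)cc1)[C@H](O[Si](C)(C)C(C)(C)C)c1ccc(OC)c(OC)c1
A4 | alternative 2 | (R)-1-(4-methoxyphenyl)allyl 3-hydroxypropanoate | C=C[C@@H](OC(=O)CCO)c1ccc(OC)cc1
A5 | alternative 2 | (R,E)-2-(hydroxymethyl)-5-(4-methoxyphenyl)pent-4-enoic acid | OC[C@@H](C/C=C/c1ccc(OC)cc1)C(=O)O
A6 | alternative 3 | {[(1Z,4E)-1-(3,4-dimethoxyphenyl)-5-(4-methoxyphenyl)penta-1,4-dien-1-yl]oxy}trimethylsilane | C[Si](C)(C)O/C(=C\C/C=C/c1ccc(OC)cc1)c1ccc(OC)c(OC)c1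
A7 | alternative 3 | (R,E)-1-(3,4-dimethoxyphenyl)-2-(hydroxymethyl)-5-(4-methoxyphenyl)pent-4-en-1-one | OC[C@@H](C/C=C/c1ccc(OC)cc1)C(=O)c1ccc(OC)c(OC)c1
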